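**Retrosynthetic overview**

1. Target 31 ⇐ 28 by late ortho-lithiation/formylation and MOM removal; the C3 carbinol comes from oxazaborolidine-catalysed reduction of 3-ketone 27.
2. Ring A (closed last) ⇐ intramolecular McMurry coupling (C1=C10) of keto-aldehyde 24; C1 and C2 come from an allyl unit.
3. C4 (quaternary) and the C5 stereocentre ⇐ Ueno–Stork bromoacetal radical cyclisation of allylic alcohol 16; the C10 carbinol relays its configuration to C5.
4. 16 ⇐ enone 15 by ketoreductase 1,2-reduction; 15 ⇐ ring B ketone 13 by Saegusa–Ito dehydrogenation.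
5. 13 ⇐ Cu-catalysed asymmetric conjugate addition of Me3Al to 2-methylcyclohex-2-enone (C8, first stereocentre), then trans-alkylation (C9) with benzylic bromide 8 from methyl 3,5-dihydroxybenzoate. Ring order: arene (bought), ring B (bought as enone), ring A (built).

Conventions: locants C1–C11 follow terpenoid numbering of the decalin (C3 carbinol, C4 gem-dimethyl, C5 ring-fusion CH, C8 CHMe, C9 quaternary C, C10 olefinic ring-fusion C, C11 benzylic CH2). ArCH2 = [2,6-bis(methoxymethoxy)-4-({[tri(propan-2-yl)silyl]oxy}methyl)phenyl]methyl.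

Assumption: the target is taken as the open hydroxy-aldehyde drawn (it can equilibrate with its lactol), and the ketoreductase of step 10 is taken to be found by screening a commercial enzyme panel.

**Route**

Step 1
Reactants: 1 methyl 3,5-dihydroxybenzoate
Product: 2 methyl 3,5-bis(methoxymethoxy)benzoate
Conditions: MOMCl (2.5 equiv), i-Pr2NEt, CH2Cl2, 0 °C → rt
Reagents that add atoms: chloromethyl methyl ether, COCCl
Why: Double O-alkylation of the phenols gives MOM ethers that survive bases and later direct ortho-lithiation; no stereocentre.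

Step 2
Reactants: 2 methyl 3,5-bis(methoxymethoxy)benzoate
Product: 3 [3,5-bis(methoxymethoxy)phenyl]methanol
Conditions: LiAlH4, THF, 0 °C; Fieser work-up
Reagents that add atoms: none
Why: Hydride reduction of the ester to the benzylic alcohol leaves the acetal-type MOM ethers untouched.

Step 3
Reactants: 3 [3,5-bis(methoxymethoxy)phenyl]methanol
Product: 4 {[3,5-bis(methoxymethoxy)phenyl]methoxy}tri(propan-2-yl)silane
Conditions: TIPSCl, imidazole, DMF, rt
Reagents that add atoms: chlorotri(propan-2-yl)silane, CC(C)[Si](Cl)(C(C)C)C(C)C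
Why: Silylation gives a primary TIPS ether that withstands organolithiums, enolates, radicals and mild acid until step 19.

Step 4
Reactants: 4 {[3,5-bis(methoxymethoxy)phenyl]methoxy}tri(propan-2-yl)silane
Product: 6 2,6-bis(methoxymethoxy)-4-({[tri(propan-2-yl)silyl]oxy}methyl)benzaldehyde, via aryllithium 5 (not isolated)
Conditions: n-BuLi, THF, 0 °C; DMF, 0 °C → rt; H2O
Reagents that add atoms: N,N-dimethylformamide, CN(C)C=O
Why: Directed ortho-metalation occurs at the doubly activated position between the two OMOM groups, and the aryllithium is formylated by DMF.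

Step 5
Reactants: 6 2,6-bis(methoxymethoxy)-4-({[tri(propan-2-yl)silyl]oxy}methyl)benzaldehyde
Product: 7 [2,6-bis(methoxymethoxy)-4-({[tri(propan-2-yl)silyl]oxy}methyl)phenyl]methanol
Conditions: NaBH4, MeOH/THF, 0 °C
Reagents that add atoms: none
Why: Simple borohydride reduction of the aryl aldehyde.

Step 6
Reactants: 7 [2,6-bis(methoxymethoxy)-4-({[tri(propan-2-yl)silyl]oxy}methyl)phenyl]methanol
Product: 8 {[4-(bromomethyl)-3,5-bis(methoxymethoxy)phenyl]methoxy}tri(propan-2-yl)silane (ArCH2Br)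
Conditions: CBr4, PPh3, CH2Cl2, 0 °C; used at once
Reagents that add atoms: carbon tetrabromide, BrC(Br)(Br)Br
Why: Appel bromination is neutral, so the acid-labile MOM and silyl groups and the electron-rich benzylic bromide survive.

Step 7
Reactants: 9 2-methylcyclohex-2-en-1-one
Product: 11 trimethyl{[(3R)-2,3-dimethylcyclohex-1-en-1-yl]oxy}silane, via aluminium enolate 10 (not isolated)
Conditions: Me3Al (1.3 equiv), CuO2C(2-thienyl) (3 mol %), chiral biaryl phosphoramidite ligand (6 mol %, enantiomer chosen for 3R), Et2O, −30 °C; then TMSOTf, −30 → 0 °C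
Reagents that add atoms: trimethylaluminium, C[Al](C)C; trimethylsilyl trifluoromethanesulfonate, C[Si](C)(C)OS(=O)(=O)C(F)(F)F
Why: Copper-catalysed asymmetric conjugate addition sets C8 (R) under ligand control, and O-silylation stores the regiodefined tetrasubstituted enolate.

Step 8
Reactants: 11 trimethyl{[(3R)-2,3-dimethylcyclohex-1-en-1-yl]oxy}silane; 8 ArCH2Br
Product: 13 (2S,3R)-2-(ArCH2)-2,3-dimethylcyclohexan-1-one, via lithium enolate 12 (not isolated)
Conditions: MeLi, THF, 0 °C; then HMPA and 8, −78 → 0 °C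
Reagents that add atoms: none
Why: Regiospecific enolate alkylation builds the C9 quaternary centre; the bromide enters anti to the pseudo-axial C8 methyl, so ArCH2 is trans to it and the two methyls are cis (C9 = S).

Step 9
Reactants: 13 (2S,3R)-2-(ArCH2)-2,3-dimethylcyclohexan-1-one
Product: 15 (5R,6S)-6-(ArCH2)-5,6-dimethylcyclohex-2-en-1-one, via silyl enol ether 14 (not isolated)
Conditions: LiN(i-Pr)2, TMSCl, THF, −78 °C; then Pd(OAc)2 (1.05 equiv), MeCN, rt
Reagents that add atoms: none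
Why: Saegusa–Ito dehydrogenation can only give the C5=C6 enone because C9 is quaternary and the ketone enolises solely towards C5.

Step 10
Reactants: 15 (5R,6S)-6-(ArCH2)-5,6-dimethylcyclohex-2-en-1-one
Product: 16 (1R,5R,6S)-6-(ArCH2)-5,6-dimethylcyclohex-2-en-1-ol
Conditions: ketoreductase (KRED, NADPH-dependent alcohol dehydrogenase), NADP+ (cat.), i-PrOH, KH2PO4/K2HPO4 buffer pH 7, MgSO4, DMSO (15% v/v), 30 °C
Reagents that add atoms: none
Why: Enzymatic 1,2-reduction by a ketoreductase (the class that reduces 2-benzyl-2-methylcyclohexane-1,3-diones next to the same kind of quaternary carbon) sets the C10 carbinol (R, OH cis to ArCH2) under enzyme control, where substrate bias alone is weak.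

Step 11
Reactants: 16 (1R,5R,6S)-6-(ArCH2)-5,6-dimethylcyclohex-2-en-1-ol
Product: 17 (3R,4S,5R)-4-(ArCH2)-3-(2-bromo-1-ethoxy-2-methylpropoxy)-4,5-dimethylcyclohex-1-ene (acetal-carbon epimers)
Conditions: 1-ethoxy-2-methylprop-1-ene (3 equiv), NBS (1.1 equiv), CH2Cl2, −78 → −20 °C
Reagents that add atoms: 1-ethoxy-2-methylprop-1-ene, CCOC=C(C)C; N-bromosuccinimide, O=C1CCC(=O)N1Br
Why: Haloacetalisation (Ueno–Stork precursor): the enol ether is far more nucleophilic than the arene or ring alkene, and the allylic alcohol traps the bromo-oxocarbenium ion.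

Step 12
Reactants: 17 bromoacetal
Product: 18 (3aS,6R,7S,7aR)-7-(ArCH2)-2-ethoxy-3,3,6,7-tetramethyloctahydro-1-benzofuran (C2 epimers)
Conditions: Bu3SnH (1.3 equiv, syringe pump), AIBN (0.1 equiv), PhH, 80 °C
Reagents that add atoms: none
Why: Ueno–Stork 5-exo-trig radical cyclisation forms the C4–C5 bond and the C4 quaternary carbon; the five-membered ring must be cis-fused, so C4 enters cis to the C10 oxygen and H5 ends cis to the C9 methyl, as in the target.

Step 13
Reactants: 18 bicyclic acetal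
Product: 19 (3aS,6R,7S,7aR)-7-(ArCH2)-3,3,6,7-tetramethyloctahydro-1-benzofuran-2-ol (lactol, C2 epimers)
Conditions: AcOH/H2O/THF (3:1:1), 45 °C
Reagents that add atoms: water, O
Why: Mild hydrolysis of the furanoside-type acetal unmasks C3 at the aldehyde level without touching aryl MOM or TIPS ethers.

Step 14
Reactants: 19 lactol
Product: 20 (1R,2S,3R,6S)-2-(ArCH2)-6-(3-hydroxy-2-methylhex-5-en-2-yl)-2,3-dimethylcyclohexan-1-ol (side-chain carbinol epimers)
Conditions: CH2=CHCH2MgBr (3 equiv), THF, 0 °C → rt; H2O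
Reagents that add atoms: allylmagnesium bromide, C=CC[Mg]Br
Why: Grignard addition to the open hydroxy-aldehyde form brings in C2 and C1; the new C3 carbinol forms as both epimers, which converge at ketone 27.

Step 15
Reactants: 20 diol
Product: 21 (1R,2S,3R,6S)-2-(ArCH2)-6-{3-[(tert-butyldimethylsilyl)oxy]-2-methylhex-5-en-2-yl}-2,3-dimethylcyclohexan-1-ol (C3 epimers)
Conditions: TBSOTf (1.1 equiv), 2,6-lutidine, CH2Cl2, −78 °C
Reagents that add atoms: tert-butyldimethylsilyl trifluoromethanesulfonate, CC(C)(C)[Si](C)(C)OS(=O)(=O)C(F)(F)F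
Why: Selective silylation: the side-chain OH is neopentylic on one side only, whereas the ring OH lies between the C9 quaternary carbon and the carbon bearing the tert-alkyl group and stays free.

Step 16
Reactants: 21 mono-silyl ether
Product: 22 (2S,3R,6S)-2-(ArCH2)-6-{3-[(tert-butyldimethylsilyl)oxy]-2-methylhex-5-en-2-yl}-2,3-dimethylcyclohexan-1-one (C3 epimers)
Conditions: Dess–Martin periodinane, NaHCO3, CH2Cl2, rt
Reagents that add atoms: none
Why: Buffered periodinane oxidation returns the C10 ketone under non-enolising conditions, so the kinetically set C5 centre is kept.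

Step 17
Reactants: 22 ketone
Product: 24 3-[(tert-butyldimethylsilyl)oxy]-4-[(1S,3S,4R)-3-(ArCH2)-3,4-dimethyl-2-oxocyclohexyl]-4-methylpentanal (C3 epimers), via diol 23 (not isolated)
Conditions: OsO4 (2 mol %), NaIO4 (4 equiv), 2,6-lutidine, 1,4-dioxane/H2O, rt
Reagents that add atoms: sodium periodate, [Na+].[O-]I(=O)(=O)=O (oxygen delivered through catalytic OsO4, O=[Os](=O)(=O)=O)
Why: Lemieux–Johnson cleavage turns the terminal alkene into the C1 aldehyde while sparing the electron-rich arene that ozone would attack.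

Step 18
Reactants: 24 keto-aldehyde
Product: 25 (1S,2R,4aR)-1-(ArCH2)-6-[(tert-butyldimethylsilyl)oxy]-1,2,5,5-tetramethyl-1,2,3,4,4a,5,6,7-octahydronaphthalene (C6 epimers)
Conditions: TiCl3(DME)1.5, Zn–Cu couple, DME, reflux; 24 added over 20 h by syringe pump
Reagents that add atoms: none
Why: Intramolecular McMurry coupling of the 1,6-keto-aldehyde closes ring A and places the alkene exactly between C1 and C10; no new stereocentre forms and C5 is locked once C10 is sp2.

Step 19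
Reactants: 25 silyl-protected alkene
Product: 26 (5S,6R,8aR)-5-{[4-(hydroxymethyl)-2,6-bis(methoxymethoxy)phenyl]methyl}-1,1,5,6-tetramethyl-1,2,3,5,6,7,8,8a-octahydronaphthalen-2-ol (C2 epimers)
Conditions: Bu4NF, THF, rt → 45 °C
Reagents that add atoms: none
Why: Fluoride cleaves both silyl ethers (secondary TBS and benzylic TIPS) and leaves MOM ethers and the alkene alone.

Step 20
Reactants: 26 diol
Product: 27 4-{[(1S,2R,4aR)-1,2,5,5-tetramethyl-6-oxo-1,2,3,4,4a,5,6,7-octahydronaphthalen-1-yl]methyl}-3,5-bis(methoxymethoxy)benzaldehyde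
Conditions: Dess–Martin periodinane (3 equiv), NaHCO3, CH2Cl2, 0 °C → rt
Reagents that add atoms: none
Why: Double oxidation merges both C3 epimers into one β,γ-unsaturated ketone, which cannot conjugate through the quaternary C4 and is kept buffered, and needs no differentiation of the two hydroxyls.

Step 21
Reactants: 27 keto-aldehyde
Product: 28 (2R,5S,6R,8aR)-5-{[4-(hydroxymethyl)-2,6-bis(methoxymethoxy)phenyl]methyl}-1,1,5,6-tetramethyl-1,2,3,5,6,7,8,8a-octahydronaphthalen-2-ol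
Conditions: (S)-Me-CBS oxazaborolidine (0.3 equiv), BH3·SMe2 (2.5 equiv, slow addition), THF, −20 °C; then H2O
Reagents that add atoms: none
Why: Corey–Bakshi–Shibata reduction: the ketone has a quaternary carbon (C4) on one side and a CH2 (C2) on the other, so the (S)-catalyst gives the (3R) alcohol (OH cis to H5) by catalyst control; the aryl aldehyde is reduced back to CH2OH in the same pot.

Step 22
Reactants: 28 diol
Product: 30 6-(hydroxymethyl)-3-{[(1S,2R,4aR,6R)-6-hydroxy-1,2,5,5-tetramethyl-1,2,3,4,4a,5,6,7-octahydronaphthalen-1-yl]methyl}-2,4-bis(methoxymethoxy)benzaldehyde, via trilithio species 29 (not isolated)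
Conditions: n-BuLi (4.5 equiv), TMEDA, THF, −78 → 0 °C; DMF, −78 °C → rt; H2O
Reagents that add atoms: N,N-dimethylformamide, CN(C)C=O
Why: Directed ortho-metalation: after both hydroxyls are deprotonated, the ring position between OMOM and CH2OLi is lithiated (the two free positions are equivalent) and formylated.

Step 23
Reactants: 30 bis-MOM aldehyde
Product: 31 2,4-dihydroxy-6-(hydroxymethyl)-3-{[(1S,2R,4aR,6R)-6-hydroxy-1,2,5,5-tetramethyl-1,2,3,4,4a,5,6,7-octahydronaphthalen-1-yl]methyl}benzaldehyde (target)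
Conditions: 3 M aq. HCl/THF (1:3), 40 °C
Reagents that add atoms: none
Why: Acid hydrolysis of the two aryl MOM acetals; the formyl group makes both phenols and the arene poor nucleophiles, so the trisubstituted alkene is not attacked, and water as co-solvent avoids a cyclic methyl acetal.

**Compound list**

1 | methyl 3,5-dihydroxybenzoate | COC(=O)c1cc(O)cc(O)c1 | starting material
2 | methyl 3,5-bis(methoxymethoxy)benzoate | COCOc1cc(cc(OCOC)c1)C(=O)OC | intermediate
3 | [3,5-bis(methoxymethoxy)phenyl]methanol | COCOc1cc(CO)cc(OCOC)c1 | intermediate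
4 | {[3,5-bis(methoxymethoxy)phenyl]methoxy}tri(propan-2-yl)silane | COCOc1cc(CO[Si](C(C)C)(C(C)C)C(C)C)cc(OCOC)c1 | intermediate
5 | [2,6-bis(methoxymethoxy)-4-({[tri(propan-2-yl)silyl]oxy}methyl)phenyl]lithium | [Li]c1c(OCOC)cc(CO[Si](C(C)C)(C(C)C)C(C)C)cc1OCOC | intermediate (not isolated)
6 | 2,6-bis(methoxymethoxy)-4-({[tri(propan-2-yl)silyl]oxy}methyl)benzaldehyde | O=Cc1c(OCOC)cc(CO[Si](C(C)C)(C(C)C)C(C)C)cc1OCOC | intermediate
7 | [2,6-bis(methoxymethoxy)-4-({[tri(propan-2-yl)silyl]oxy}methyl)phenyl]methanol | OCc1c(OCOC)cc(CO[Si](C(C)C)(C(C)C)C(C)C)cc1OCOC | intermediate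
8 | {[4-(bromomethyl)-3,5-bis(methoxymethoxy)phenyl]methoxy}tri(propan-2-yl)silane | BrCc1c(OCOC)cc(CO[Si](C(C)C)(C(C)C)C(C)C)cc1OCOC | intermediate
9 | 2-methylcyclohex-2-en-1-one | CC1=CCCCC1=O | starting material
10 | dimethylaluminium (3R)-2,3-dimethylcyclohex-1-en-1-olate | C[C@@H]1CCCC(O[Al](C)C)=C1C | intermediate (not isolated)
11 | trimethyl{[(3R)-2,3-dimethylcyclohex-1-en-1-yl]oxy}silane | C[C@@H]1CCCC(O[Si](C)(C)C)=C1C | intermediate
12 | lithium (3R)-2,3-dimethylcyclohex-1-en-1-olate | C[C@@H]1CCCC(O[Li])=C1C | intermediate (not isolated)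
13 | (2S,3R)-2-(ArCH2)-2,3-dimethylcyclohexan-1-one | C[C@@H]1CCCC(=O)[C@@]1(C)Cc1c(OCOC)cc(CO[Si](C(C)C)(C(C)C)C(C)C)cc1OCOC | intermediate
14 | {[(5R,6S)-6-(ArCH2)-5,6-dimethylcyclohex-1-en-1-yl]oxy}trimethylsilane | C[C@@H]1CCC=C(O[Si](C)(C)C)[C@@]1(C)Cc1c(OCOC)cc(CO[Si](C(C)C)(C(C)C)C(C)C)cc1OCOC | intermediate (not isolated)
15 | (5R,6S)-6-(ArCH2)-5,6-dimethylcyclohex-2-en-1-one | C[C@@H]1CC=CC(=O)[C@@]1(C)Cc1c(OCOC)cc(CO[Si](C(C)C)(C(C)C)C(C)C)cc1OCOC | intermediate
16 | (1R,5R,6S)-6-(ArCH2)-5,6-dimethylcyclohex-2-en-1-ol | C[C@@H]1CC=C[C@@H](O)[C@@]1(C)Cc1c(OCOC)cc(CO[Si](C(C)C)(C(C)C)C(C)C)cc1OCOC | intermediate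
17 | (3R,4S,5R)-4-(ArCH2)-3-(2-bromo-1-ethoxy-2-methylpropoxy)-4,5-dimethylcyclohex-1-ene, acetal carbon unassigned | C[C@@H]1CC=C[C@@H](OC(OCC)C(C)(C)Br)[C@@]1(C)Cc1c(OCOC)cc(CO[Si](C(C)C)(C(C)C)C(C)C)cc1OCOC | intermediate
18 | (3aS,6R,7S,7aR)-7-(ArCH2)-2-ethoxy-3,3,6,7-tetramethyloctahydro-1-benzofuran, C2 unassigned | C[C@@H]1CC[C@@H]2[C@@H](OC(OCC)C2(C)C)[C@@]1(C)Cc1c(OCOC)cc(CO[Si](C(C)C)(C(C)C)C(C)C)cc1OCOC | intermediate
19 | (3aS,6R,7S,7aR)-7-(ArCH2)-3,3,6,7-tetramethyloctahydro-1-benzofuran-2-ol, C2 unassigned | C[C@@H]1CC[C@@H]2[C@@H](OC(O)C2(C)C)[C@@]1(C)Cc1c(OCOC)cc(CO[Si](C(C)C)(C(C)C)C(C)C)cc1OCOC | intermediate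
20 | (1R,2S,3R,6S)-2-(ArCH2)-6-(3-hydroxy-2-methylhex-5-en-2-yl)-2,3-dimethylcyclohexan-1-ol, both side-chain carbinol epimers | C[C@@H]1CC[C@@H](C(C)(C)C(O)CC=C)[C@@H](O)[C@@]1(C)Cc1c(OCOC)cc(CO[Si](C(C)C)(C(C)C)C(C)C)cc1OCOC | intermediate
21 | (1R,2S,3R,6S)-2-(ArCH2)-6-{3-[(tert-butyldimethylsilyl)oxy]-2-methylhex-5-en-2-yl}-2,3-dimethylcyclohexan-1-ol, both C3 epimers | C[C@@H]1CC[C@@H](C(C)(C)C(CC=C)O[Si](C)(C)C(C)(C)C)[C@@H](O)[C@@]1(C)Cc1c(OCOC)cc(CO[Si](C(C)C)(C(C)C)C(C)C)cc1OCOC | intermediate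
22 | (2S,3R,6S)-2-(ArCH2)-6-{3-[(tert-butyldimethylsilyl)oxy]-2-methylhex-5-en-2-yl}-2,3-dimethylcyclohexan-1-one, both C3 epimers | C[C@@H]1CC[C@@H](C(C)(C)C(CC=C)O[Si](C)(C)C(C)(C)C)C(=O)[C@@]1(C)Cc1c(OCOC)cc(CO[Si](C(C)C)(C(C)C)C(C)C)cc1OCOC | intermediate
23 | (2S,3R,6S)-2-(ArCH2)-6-{3-[(tert-butyldimethylsilyl)oxy]-5,6-dihydroxy-2-methylhexan-2-yl}-2,3-dimethylcyclohexan-1-one | C[C@@H]1CC[C@@H](C(C)(C)C(CC(O)CO)O[Si](C)(C)C(C)(C)C)C(=O)[C@@]1(C)Cc1c(OCOC)cc(CO[Si](C(C)C)(C(C)C)C(C)C)cc1OCOC | intermediate (not isolated)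
24 | 3-[(tert-butyldimethylsilyl)oxy]-4-[(1S,3S,4R)-3-(ArCH2)-3,4-dimethyl-2-oxocyclohexyl]-4-methylpentanal, both C3 epimers | C[C@@H]1CC[C@@H](C(C)(C)C(CC=O)O[Si](C)(C)C(C)(C)C)C(=O)[C@@]1(C)Cc1c(OCOC)cc(CO[Si](C(C)C)(C(C)C)C(C)C)cc1OCOC | intermediate
25 | (1S,2R,4aR)-1-(ArCH2)-6-[(tert-butyldimethylsilyl)oxy]-1,2,5,5-tetramethyl-1,2,3,4,4a,5,6,7-octahydronaphthalene, both C6 epimers | C[C@@H]1CC[C@@H]2C(=CCC(O[Si](C)(C)C(C)(C)C)C2(C)C)[C@@]1(C)Cc1c(OCOC)cc(CO[Si](C(C)C)(C(C)C)C(C)C)cc1OCOC | intermediate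
26 | (5S,6R,8aR)-5-{[4-(hydroxymethyl)-2,6-bis(methoxymethoxy)phenyl]methyl}-1,1,5,6-tetramethyl-1,2,3,5,6,7,8,8a-octahydronaphthalen-2-ol, both C2 epimers | C[C@@H]1CC[C@@H]2C(=CCC(O)C2(C)C)[C@@]1(C)Cc1c(OCOC)cc(CO)cc1OCOC | intermediate
27 | 4-{[(1S,2R,4aR)-1,2,5,5-tetramethyl-6-oxo-1,2,3,4,4a,5,6,7-octahydronaphthalen-1-yl]methyl}-3,5-bis(methoxymethoxy)benzaldehyde | C[C@@H]1CC[C@@H]2C(=CCC(=O)C2(C)C)[C@@]1(C)Cc1c(OCOC)cc(C=O)cc1OCOC | intermediate
28 | (2R,5S,6R,8aR)-5-{[4-(hydroxymethyl)-2,6-bis(methoxymethoxy)phenyl]methyl}-1,1,5,6-tetramethyl-1,2,3,5,6,7,8,8a-octahydronaphthalen-2-ol | C[C@@H]1CC[C@@H]2C(=CC[C@@H](O)C2(C)C)[C@@]1(C)Cc1c(OCOC)cc(CO)cc1OCOC | intermediate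
29 | trilithio derivative of 28 (both alkoxides and the ring carbon next to CH2OLi) | C[C@@H]1CC[C@@H]2C(=CC[C@@H](O[Li])C2(C)C)[C@@]1(C)Cc1c(OCOC)cc(CO[Li])c([Li])c1OCOC | intermediate (not isolated)
30 | 6-(hydroxymethyl)-3-{[(1S,2R,4aR,6R)-6-hydroxy-1,2,5,5-tetramethyl-1,2,3,4,4a,5,6,7-octahydronaphthalen-1-yl]methyl}-2,4-bis(methoxymethoxy)benzaldehyde | C[C@@H]1CC[C@@H]2C(=CC[C@@H](O)C2(C)C)[C@@]1(C)Cc1c(OCOC)cc(CO)c(C=O)c1OCOC | intermediate
31 | 2,4-dihydroxy-6-(hydroxymethyl)-3-{[(1S,2R,4aR,6R)-6-hydroxy-1,2,5,5-tetramethyl-1,2,3,4,4a,5,6,7-octahydronaphthalen-1-yl]methyl}benzaldehyde | C[C@@H]1CC[C@@H]2C(=CC[C@@H](O)C2(C)C)[C@@]1(C)Cc1c(O)cc(CO)c(C=O)c1O | target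

**Step count and risks**

Total: 23 steps. Longest linear sequence: 22 steps (1 → 8 → 13 → 31; step 7 is the one-step branch from 9).

Most likely to fail:

Step 10 (ketoreductase on the hindered enone). The carbonyl sits next to a quaternary carbon, and the screening panel may give no enzyme with a useful rate or diastereoselectivity. The fallback sets out from 15 and comes back at 16. Luche reduction (NaBH4, CeCl3·7H2O, MeOH, −78 °C) gives 16 together with its C1 epimer (1S,5R,6S)-6-(ArCH2)-5,6-dimethylcyclohex-2-en-1-ol F1. The two are separated on silica, and F1 is oxidised back to 15 with Dess–Martin periodinane and recycled. Stereocontrol then rests on separation and recycling and no longer on the catalyst.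

Step 18 (McMurry ring closure). The ketone is flanked by a quaternary carbon and a tert-alkyl-bearing CH. The Lewis-acidic low-valent titanium could also epimerise C5 (the two C5 epimers of 24 are close in energy) or attack the MOM ethers. The fallback sets out from 24 and comes back at 25. SmI2 (THF, −78 °C → rt) effects intramolecular pinacol coupling without enolisation, giving the cis-diol (1S,2R,4aS)-1-(ArCH2)-6-[(tert-butyldimethylsilyl)oxy]-1,2,5,5-tetramethyldecahydronaphthalene-8,8a-diol F2. 1,1'-Thiocarbonyldiimidazole and DMAP in toluene at 100 °C convert it into the cyclic 8,8a-thionocarbonate of that diol F3. Corey–Winter elimination with P(OMe)3 at 110 °C then gives 25 with the alkene at the same position.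

Step 22 (late ortho-lithiation). A trianion has to form, and lateral lithiation at C11 or allylic deprotonation could compete. The fallback sets out from 28 and comes back at 30. NBS (1.0 equiv, MeCN, −20 °C) brominates the only free, strongly activated ring position, giving [2-bromo-4-{[(1S,2R,4aR,6R)-6-hydroxy-1,2,5,5-tetramethyl-1,2,3,4,4a,5,6,7-octahydronaphthalen-1-yl]methyl}-3,5-bis(methoxymethoxy)phenyl]methanol F4. After deprotonation of the two hydroxyls with NaH, bromine–lithium exchange (t-BuLi, THF, −78 °C) and a DMF quench place the formyl group regiospecifically.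

**Further compounds**

F1 | step 10 | (1S,5R,6S)-6-(ArCH2)-5,6-dimethylcyclohex-2-en-1-ol | C[C@@H]1CC=C[C@H](O)[C@@]1(C)Cc1c(OCOC)cc(CO[Si](C(C)C)(C(C)C)C(C)C)cc1OCOC
F2 | step 18 | (1S,2R,4aS)-1-(ArCH2)-6-[(tert-butyldimethylsilyl)oxy]-1,2,5,5-tetramethyldecahydronaphthalene-8,8a-diol (cis-diol; C6, C8 and C8a as formed) | C[C@@H]1CC[C@@H]2C(O)(C(O)CC(O[Si](C)(C)C(C)(C)C)C2(C)C)[C@@]1(C)Cc1c(OCOC)cc(CO[Si](C(C)C)(C(C)C)C(C)C)cc1OCOC
F3 | step 18 | cyclic 8,8a-thionocarbonate of F2 | C[C@@H]1CC[C@@H]2C3(OC(=S)OC3CC(O[Si](C)(C)C(C)(C)C)C2(C)C)[C@@]1(C)Cc1c(OCOC)cc(CO[Si](C(C)C)(C(C)C)C(C)C)cc1OCOC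
F4 | step 22 | [2-bromo-4-{[(1S,2R,4aR,6R)-6-hydroxy-1,2,5,5-tetramethyl-1,2,3,4,4a,5,6,7-octahydronaphthalen-1-yl]methyl}-3,5-bis(methoxymethoxy)phenyl]methanol | C[C@@H]1CC[C@@H]2C(=CC[C@@H](O)C2(C)C)[C@@]1(C)Cc1c(OCOC)cc(CO)c(Br)c1OCOC
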